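**Retrosynthetic overview**

1. 1,3-Di-O-caffeoylquinic acid ⇐ acid hydrolysis of four aryl acetates and of a butane-2,3-diacetal on O4/O5 ⇐ C7 carboxyl from a CH2OSi group (desilylation, two-stage oxidation) once both esters are in place.
2. The two ester C–O bonds at O1 and O3 ⇐ one cis-1,3-diol plus 3,4-di-O-acetylcaffeoyl chloride (two steps from caffeic acid).
3. The 1,3-diol ⇐ hydride opening at C2 of a C1–C2 oxirane ⇐ hydroxyl-directed epoxidation of the C1=C2 bond of a shikimate-derived allylic alcohol (ester reduced, O7 silylated, O4/O5 as diacetal) ⇐ (−)-shikimic acid and butane-2,3-dione.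
4. Feature used: on the cyclohexane ring, O1 on the quaternary C1 and O3 on C3 are cis and 1,3-related; shikimic acid already has C3, C4 and C5 correct and has the C1=C2 double bond next to the allylic O3–H, which can hand an oxygen to C1 on its own face.
5. Ring order: carbocycle taken from shikimic acid; trans-fused 1,4-dioxane (diacetal) closed in step 1; oxirane closed in step 4 and opened in step 5; dioxane opened in step 12.

Key step: step 4

Remark on the chemistry: ring atoms are numbered as in quinic and shikimic acid (C1 carries the carboxyl carbon C7; O3 is cis to O4, O5 is trans to O4). Read from the target SMILES, the secondary ester sits on O3 and O1 is cis to O3; the route is built on that reading.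

**Step 1**
Reactants: 1 (−)-shikimic acid; 2 butane-2,3-dione
Product: 4 methyl 4,5-O-[(2S,3S)-2,3-dimethoxybutane-2,3-diyl]shikimate (trans-fused 1,4-dioxane chair with both OMe axial; O3–H free), via methyl shikimate 3 (not isolated)
Conditions: MeOH, HC(OMe)3, CSA (cat.), reflux
Reagents that add atoms: methanol, CO (ester OMe and both acetal OMe); trimethyl orthoformate, COC(OC)OC (water scavenger, can also supply OMe)
Why: Fischer esterification and butane-2,3-diacetal formation run in the same acidic methanol, and under thermodynamic control the diacetal should take the trans-diequatorial 4,5-diol rather than the cis-3,4-diol, because only there can a trans-fused dioxane chair with two axial, anomerically stabilised methoxy groups form (this also fixes both acetal stereocentres), while C3, C4 and C5 are untouched.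

**Step 2**
Reactants: 4 methyl 4,5-O-diacetal shikimate
Product: 5 allylic diol (1-hydroxymethyl-cyclohexene; C3, C4, C5 as in shikimic acid; O4/O5 as diacetal; O3–H and O7–H free)
Conditions: i-Bu2AlH (DIBAL-H, 3.5 equiv), CH2Cl2, −78 → 0 °C; aq. Rochelle salt
Reagents that add atoms: none
Why: 1,2-reduction of the α,β-unsaturated ester by i-Bu2AlH at low temperature should stop cleanly at the allylic alcohol (the free O3–H only consumes one extra hydride) and leaves the diacetal alone.

**Step 3**
Reactants: 5 allylic diol
Product: 6 7-O-tert-butyldimethylsilyl allylic alcohol (O3–H free; precursor of the key step)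
Conditions: TBSCl (1.05 equiv), imidazole, CH2Cl2, 0 °C
Reagents that add atoms: tert-butyldimethylsilyl chloride, CC(C)(C)[Si](C)(C)Cl
Why: silylation of the primary alcohol is much faster than that of the pseudoaxial secondary O3–H flanked by the diacetal, so O3–H should stay free as the directing group.

**Step 4**
Reactants: 6 7-O-TBS allylic alcohol
Product: 7 1,2-epoxy alcohol (oxirane oxygen on the face of O3, cis to O3 and O4; O3–H free)
Conditions: VO(acac)2 (5 mol %), t-BuOOH (anhydrous, in decane, 1.5 equiv), CH2Cl2, 0 °C → rt
Reagents that add atoms: tert-butyl hydroperoxide, CC(C)(C)OO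
Why: VO(acac)2 is oxidised by t-BuOOH to a pentavalent oxovanadium alkoxide that binds O3 of 6 and the tert-butylperoxide side by side, and the coordinated peroxide oxygen is then handed to the C1=C2 π bond inside this complex, forming the C1–O and C2–O bonds together. The closest known reaction type is the vanadium-catalysed, hydroxyl-directed epoxidation of cyclohex-2-enols, which gives the syn epoxy alcohols. The oxirane closes by concerted suprafacial transfer of one oxygen atom across the double bond (a [2+1] addition without an open intermediate). Both new stereocentres, C1 and C2, are controlled by the configured C3: the oxygen has to arrive on the face of O3, so the new C1–O bond is cis to O3 and O4 as in the target, and C2 follows from the suprafacial addition. The step needs facial selectivity and preference for epoxidation over oxidation of the carbinol; these should be secured because the trans-fused diacetal holds O4 and O5 equatorial and so O3 pseudoaxial (the geometry from which delivery is fastest), O3–H is the only free hydroxyl (O7 is silylated and cannot direct), and the trisubstituted alkene is electron-rich once the ester is reduced.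

**Step 5**
Reactants: 7 1,2-epoxy alcohol
Product: 8 cis-1,3-diol (tertiary O1–H and secondary O3–H both axial and free; C2 is CH2; O7 silylated; O4/O5 diacetal)
Conditions: LiBHEt3 (3 equiv), THF, 0 °C → rt; then H2O
Reagents that add atoms: none
Why: SN2 hydride opening of a trisubstituted oxirane, in which LiBHEt3 should attack the secondary C2 rather than the fully substituted C1 from the face opposite the oxirane oxygen, which in the chair locked by the diacetal is the trans-diaxial (Fürst–Plattner) mode, so the C1–O bond keeps its configuration, C2 becomes CH2 and the silyl ether is not attacked.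

**Step 6**
Reactants: 9 caffeic acid
Product: 10 3,4-di-O-acetylcaffeic acid
Conditions: Ac2O, pyridine, rt; aqueous acidic work-up
Reagents that add atoms: acetic anhydride, CC(=O)OC(C)=O
Why: acetylation of both phenols (any mixed anhydride at the carboxyl group is hydrolysed on work-up) masks the catechol against O-acylation and oxidation in later steps.

**Step 7**
Reactants: 10 3,4-di-O-acetylcaffeic acid
Product: 11 3,4-di-O-acetylcaffeoyl chloride (E)
Conditions: (COCl)2, DMF (cat.), CH2Cl2, 0 °C → rt
Reagents that add atoms: oxalyl chloride, O=C(Cl)C(=O)Cl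
Why: Vilsmeier-type chlorination of the acid by oxalyl chloride and catalytic DMF gives the acid chloride without touching the aryl acetates or the E double bond.

**Step 8**
Reactants: 8 cis-1,3-diol; 11 3,4-di-O-acetylcaffeoyl chloride
Product: 12 1,3-bis-O-(3,4-di-O-acetylcaffeoyl) derivative (O7 silylated, O4/O5 diacetal)
Conditions: 11 (5 equiv), DMAP (1 equiv), pyridine/CH2Cl2, 0 → 40 °C
Reagents that add atoms: none
Why: nucleophilic-catalysed acylation through the acylpyridinium ion from 11 and DMAP, in which O1–H and O3–H are the only hydroxyl groups, so no regiochemical question arises, and excess reagent with gentle warming should carry the slower tertiary, axial O1–H to the ester without touching a stereocentre.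

**Step 9**
Reactants: 12 bis-ester silyl ether
Product: 13 bis-ester primary alcohol (O7–H free)
Conditions: HF·pyridine, pyridine/THF, 0 °C → rt; used at once in step 10
Reagents that add atoms: none
Why: fluoride cleavage of the primary silyl ether in buffered, weakly acidic HF·pyridine should spare the esters, aryl acetates and diacetal and, unlike basic fluoride sources, should not promote the 1,2-shift of the O1 acyl group to the new O7–H.

**Step 10**
Reactants: 13 bis-ester primary alcohol
Product: 14 bis-ester aldehyde (C7 = CHO)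
Conditions: Dess–Martin periodinane, CH2Cl2, rt
Reagents that add atoms: none
Why: Dess–Martin oxidation under near-neutral conditions converts the neopentyl-type primary alcohol into the aldehyde, which has no α-hydrogen and so cannot epimerise or eliminate.

**Step 11**
Reactants: 14 bis-ester aldehyde
Product: 15 1,3-bis-O-(3,4-di-O-acetylcaffeoyl)-4,5-O-diacetal quinic acid
Conditions: NaClO2, NaH2PO4, 2-methylbut-2-ene, t-BuOH/H2O, 0 °C → rt
Reagents that add atoms: sodium chlorite, [Na+].[O-]Cl=O
Why: Pinnick oxidation (chlorous acid as oxidant, 2-methylbut-2-ene as hypochlorite scavenger) takes the aldehyde to the acid under weakly acidic conditions that spare the esters and the electron-poor cinnamoyl double bonds.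

**Step 12**
Reactants: 15 protected acid
Product: 17 1,3-di-O-caffeoylquinic acid (target), via tetraacetate diol acid 16 (not isolated)
Conditions: TFA/H2O (9:1), 0 °C → rt; evaporate; then 2 M aq. HCl/THF (1:3), rt
Reagents that add atoms: none
Why: acid hydrolysis in which aqueous TFA cleaves the diacetal to the 4,5-diol and butane-2,3-dione and dilute HCl then hydrolyses the four phenolic acetates, which are far more labile than the two alkyl cinnamate esters, while the acidic medium throughout should suppress migration of the O3 acyl group to O4 and no stereocentre is affected.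

**Compound list**

1 | (−)-shikimic acid | O[C@@H]1C=C(C(=O)O)C[C@@H](O)[C@@H]1O | starting material
2 | butane-2,3-dione | CC(=O)C(C)=O | starting material
3 | methyl shikimate (not isolated) | O[C@@H]1C=C(C(=O)OC)C[C@@H](O)[C@@H]1O | intermediate
4 | methyl 4,5-O-[(2S,3S)-2,3-dimethoxybutane-2,3-diyl]shikimate | O[C@@H]1C=C(C(=O)OC)C[C@H]2O[C@](C)(OC)[C@@](C)(OC)O[C@H]12 | intermediate
5 | 4,5-O-diacetal allylic diol (C7–OH and O3–H free) | O[C@@H]1C=C(CO)C[C@H]2O[C@](C)(OC)[C@@](C)(OC)O[C@H]12 | intermediate
6 | 7-O-TBS 4,5-O-diacetal allylic alcohol (O3–H free) | O[C@@H]1C=C(CO[Si](C)(C)C(C)(C)C)C[C@H]2O[C@](C)(OC)[C@@](C)(OC)O[C@H]12 | intermediate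
7 | 1,2-epoxy alcohol, oxirane oxygen cis to O3 | O[C@@H]1[C@@H]2O[C@]2(CO[Si](C)(C)C(C)(C)C)C[C@H]3O[C@](C)(OC)[C@@](C)(OC)O[C@H]13 | intermediate
8 | cis-1,3-diol (O1–H, O3–H free; 7-O-TBS; 4,5-O-diacetal) | O[C@@H]1C[C@@](O)(CO[Si](C)(C)C(C)(C)C)C[C@H]2O[C@](C)(OC)[C@@](C)(OC)O[C@H]12 | intermediate
9 | caffeic acid | OC(=O)/C=C/c1ccc(O)c(O)c1 | starting material
10 | 3,4-di-O-acetylcaffeic acid | CC(=O)Oc1ccc(/C=C/C(=O)O)cc1OC(C)=O | intermediate
11 | 3,4-di-O-acetylcaffeoyl chloride | CC(=O)Oc1ccc(/C=C/C(=O)Cl)cc1OC(C)=O | intermediate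
12 | 1,3-bis-O-(3,4-di-O-acetylcaffeoyl) 7-O-TBS 4,5-O-diacetal | O=C(/C=C/c1ccc(OC(C)=O)c(OC(C)=O)c1)O[C@@H]1C[C@@](OC(=O)/C=C/c2ccc(OC(C)=O)c(OC(C)=O)c2)(CO[Si](C)(C)C(C)(C)C)C[C@H]2O[C@](C)(OC)[C@@](C)(OC)O[C@H]12 | intermediate
13 | bis-ester primary alcohol (C7–OH) | O=C(/C=C/c1ccc(OC(C)=O)c(OC(C)=O)c1)O[C@@H]1C[C@@](OC(=O)/C=C/c2ccc(OC(C)=O)c(OC(C)=O)c2)(CO)C[C@H]2O[C@](C)(OC)[C@@](C)(OC)O[C@H]12 | intermediate
14 | bis-ester aldehyde (C7 = CHO) | O=C(/C=C/c1ccc(OC(C)=O)c(OC(C)=O)c1)O[C@@H]1C[C@@](OC(=O)/C=C/c2ccc(OC(C)=O)c(OC(C)=O)c2)(C=O)C[C@H]2O[C@](C)(OC)[C@@](C)(OC)O[C@H]12 | intermediate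
15 | 1,3-bis-O-(3,4-di-O-acetylcaffeoyl)-4,5-O-diacetal quinic acid | O=C(/C=C/c1ccc(OC(C)=O)c(OC(C)=O)c1)O[C@@H]1C[C@@](OC(=O)/C=C/c2ccc(OC(C)=O)c(OC(C)=O)c2)(C(=O)O)C[C@H]2O[C@](C)(OC)[C@@](C)(OC)O[C@H]12 | intermediate
16 | 1,3-bis-O-(3,4-di-O-acetylcaffeoyl)quinic acid (not isolated) | O=C(/C=C/c1ccc(OC(C)=O)c(OC(C)=O)c1)O[C@@H]1C[C@@](OC(=O)/C=C/c2ccc(OC(C)=O)c(OC(C)=O)c2)(C(=O)O)C[C@@H](O)[C@@H]1O | intermediate
17 | 1,3-di-O-caffeoylquinic acid | O=C(/C=C/c1ccc(O)c(O)c1)O[C@@H]1C[C@@](OC(=O)/C=C/c2ccc(O)c(O)c2)(C(=O)O)C[C@@H](O)[C@@H]1O | target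

**Step count**

Total step count: 12.
Longest linear sequence: 10 steps (steps 1–5 and 8–12, from (−)-shikimic acid); the acid chloride branch (steps 6–7) joins at step 8.

**Steps most likely to fail**

Step 8. The esterification may stall at the O3 monoester, because the tertiary, axial O1–H, flanked by C7 and syn-axial to the new O3 ester, attacks the acylpyridinium ion slowly; forcing it may scramble acetyl groups from the aryl acetates. Fallback, from diol 8: both cinnamoyl units are built on the ring in two stages. Heating 8 with Meldrum's acid in toluene at 100 °C (ring opening of the dioxanedione by the alcohol, a reaction that also works with tert-butanol) should give the 1,3-bis(hydrogen malonate) F1. Knoevenagel–Doebner condensation with 3,4-dihydroxybenzaldehyde (pyridine, cat. piperidine, 60 °C; condensation with decarboxylation gives the E-alkenes) should give the 1,3-bis-O-caffeoyl compound with free catechols F2. Ac2O/pyridine then acetylates the four phenols and the route is rejoined at 12.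

Step 5. Hydride attack at C2 may be slow because of the neighbouring C3 alkoxide, leaving conversion incomplete; if forced, it may partly go to C1 or strip the silyl group. Fallback, from epoxide 7: PhSeNa (from PhSeSePh and NaBH4, EtOH, rt → 60 °C), a soft nucleophile that opens trisubstituted oxiranes at the secondary carbon in the trans-diaxial sense, should give the 2-phenylselanyl 1,3-diol F3. Radical cleavage of the C–Se bond with Bu3SnH and AIBN (toluene, 80 °C) gives diol 8, where the route resumes.

Step 9. Once O7–H is free, the O1 acyl group can shift to it (1,2-acyl migration through a five-membered orthoester, downhill from tertiary to primary oxygen), which would divert material before the oxidation. Fallback, from diol 8: C7 is raised to the acid level before the esters are made.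
- TBAF in THF gives the triol F4.
- TEMPO (cat.), NaOCl (cat.) and NaClO2 in phosphate buffer (pH 6.7)/MeCN oxidise only the primary alcohol and give the 1-hydroxy acid F5.
- Allyl bromide and KHCO3 in DMF give the allyl ester F6.
- Acylation with 11 (DMAP, pyridine) gives the 1,3-bis-ester allyl ester F7.
- Pd(PPh3)4 (zerovalent palladium) with PhSiH3 in CH2Cl2 removes the allyl group under neutral conditions and gives acid 15, where the route resumes.

**Further compounds**

F1 | step 8 | 1,3-bis(hydrogen malonate) of diol 8 | OC(=O)CC(=O)O[C@@H]1C[C@@](OC(=O)CC(=O)O)(CO[Si](C)(C)C(C)(C)C)C[C@H]2O[C@](C)(OC)[C@@](C)(OC)O[C@H]12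
F2 | step 8 | 1,3-bis-O-caffeoyl 7-O-TBS 4,5-O-diacetal with free catechols | O=C(/C=C/c1ccc(O)c(O)c1)O[C@@H]1C[C@@](OC(=O)/C=C/c2ccc(O)c(O)c2)(CO[Si](C)(C)C(C)(C)C)C[C@H]2O[C@](C)(OC)[C@@](C)(OC)O[C@H]12
F3 | step 5 | 2-phenylselanyl 1,3-diol (Se trans to O1 and O3) | O[C@@H]1[C@@H]([Se]c2ccccc2)[C@@](O)(CO[Si](C)(C)C(C)(C)C)C[C@H]2O[C@](C)(OC)[C@@](C)(OC)O[C@H]12
F4 | step 9 | 4,5-O-diacetal triol (O1–H, O3–H, O7–H free) | O[C@@H]1C[C@@](O)(CO)C[C@H]2O[C@](C)(OC)[C@@](C)(OC)O[C@H]12
F5 | step 9 | 4,5-O-diacetal quinic acid | O[C@@H]1C[C@@](O)(C(=O)O)C[C@H]2O[C@](C)(OC)[C@@](C)(OC)O[C@H]12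
F6 | step 9 | allyl 4,5-O-diacetal quinate | O[C@@H]1C[C@@](O)(C(=O)OCC=C)C[C@H]2O[C@](C)(OC)[C@@](C)(OC)O[C@H]12
F7 | step 9 | allyl 1,3-bis-O-(3,4-di-O-acetylcaffeoyl)-4,5-O-diacetal quinate | O=C(/C=C/c1ccc(OC(C)=O)c(OC(C)=O)c1)O[C@@H]1C[C@@](OC(=O)/C=C/c2ccc(OC(C)=O)c(OC(C)=O)c2)(C(=O)OCC=C)C[C@H]2O[C@](C)(OC)[C@@](C)(OC)O[C@H]12
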